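**Retrosynthetic overview**

1. Numbering used (seco-guaiane): carbocycle C1–C10–C9–C8–C7–C6–C5; lactone ring O–C6–C7–C11(C13)–C12(=O); side chain C2(=O)–C3=C4–C15 on C1; C14 on C10.
2. Endgame: the crotonoyl ketone comes from a C2 aldehyde (propenyl addition, oxidation); C1(OH)–C2 from osmylation of an exocyclic C1=C2 methylene; C7 and C11 from hydrogenation of a C7=C11 butenolide; the C5 ester from acylation.
3. Key disconnection C5–C6: the cycloheptane is closed by an intramolecular vinylogous Mukaiyama aldol reaction of butenolide enal 12. Enabling feature: C6 is the γ-carbon of the γ-lactone ring and C5 is a carbinol carbon, so with a C7=C11 double bond the lactone is a butenolide whose 2-silyloxyfuran is nucleophilic at C6 toward a C5 aldehyde; the C5, C6, C9 and C10 substituents of the target are all equatorial on one twist-chair of the seven-membered ring.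
4. 12 comes from a C7–C8 reductive coupling of alkyl iodide 5 with bromobutenolide 7; C9 and C10 come from a syn-crotylboration of aldehyde 1.
5. Order of ring formation: butenolide ring (present from tetronic acid 6), then the cycloheptane (key step), then saturation of the lactone ring.

Key step: step 10

Remark: C2 of 20 is formed as a mixture of carbinol epimers and carried on as such, because C2 becomes the ketone carbon; TBS = tert-butyldimethylsilyl, TMS = trimethylsilyl, Ipc = isopinocampheyl.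

**Route**

Step 1
Reactants: 1 (tert-butyldimethylsilyloxy)acetaldehyde
Product: 2 (2S,3R)-1-[(tert-butyldimethylsilyl)oxy]-3-methylpent-4-en-2-ol
Conditions: cis-2-butene, KOt-Bu, n-BuLi, THF, −78 → −45 °C; (−)-Ipc2BOMe, −78 °C; BF3·OEt2, then 1, −78 °C; NaOH, H2O2, 0 °C → rt
Reagents that add atoms: cis-but-2-ene (C/C=C\C)
Why: Brown asymmetric crotylboration through a closed chair transition state, in which the Z geometry of the crotylborane fixes the 2,3-syn relationship and the isopinocampheyl groups derived from (+)-α-pinene choose the aldehyde face, so that C9 and C10 should be set together under reagent control.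

Step 2
Reactants: 2 (2S,3R)-1-[(tert-butyldimethylsilyl)oxy]-3-methylpent-4-en-2-ol
Product: 3 (2S,3R)-1,2-bis[(tert-butyldimethylsilyl)oxy]-3-methylpent-4-ene
Conditions: TBSOTf, 2,6-lutidine, CH2Cl2, −78 → 0 °C
Reagents that add atoms: tert-butyldimethylsilyl trifluoromethanesulfonate (CC(C)(C)[Si](C)(C)OS(=O)(=O)C(F)(F)F)
Why: Silylation of the hindered secondary alcohol with a silyl triflate protects the C9 hydroxyl until the last step and leaves both stereocenters untouched.

Step 3
Reactants: 3 (2S,3R)-1,2-bis[(tert-butyldimethylsilyl)oxy]-3-methylpent-4-ene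
Product: 4 (2S,3R)-2-[(tert-butyldimethylsilyl)oxy]-3-methylpent-4-en-1-ol
Conditions: HF·pyridine, pyridine, THF, 0 °C
Reagents that add atoms: none
Why: Selective desilylation, since the primary silyl ether is cleaved much faster than the hindered secondary one under buffered fluoride conditions.

Step 4
Reactants: 4 (2S,3R)-2-[(tert-butyldimethylsilyl)oxy]-3-methylpent-4-en-1-ol
Product: 5 tert-butyl{[(2S,3R)-1-iodo-3-methylpent-4-en-2-yl]oxy}dimethylsilane
Conditions: I2, PPh3, imidazole, CH2Cl2, 0 °C → rt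
Reagents that add atoms: iodine (II)
Why: Appel-type iodination of the primary alcohol by SN2 displacement of the alkoxyphosphonium ion, which does not touch the adjacent C9 stereocenter.

Step 5
Reactants: 6 4-hydroxy-3-methylfuran-2(5H)-one (α-methyltetronic acid)
Product: 7 4-bromo-3-methylfuran-2(5H)-one
Conditions: (COBr)2, DMF (cat.), CH2Cl2, 0 °C → rt
Reagents that add atoms: oxalyl bromide (O=C(Br)C(=O)Br)
Why: Vilsmeier-type bromination of a vinylogous acid, in which the enol oxygen is activated by the bromoiminium salt and replaced by bromide through addition–elimination.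

Step 6
Reactants: 5 tert-butyl{[(2S,3R)-1-iodo-3-methylpent-4-en-2-yl]oxy}dimethylsilane; 7 4-bromo-3-methylfuran-2(5H)-one
Product: 8 4-{(2R,3R)-2-[(tert-butyldimethylsilyl)oxy]-3-methylpent-4-en-1-yl}-3-methylfuran-2(5H)-one
Conditions: NiBr2·glyme (10 mol%), 4,4′-di-tert-butyl-2,2′-bipyridine (10 mol%), Mn powder, NaI (cat.), DMA, rt
Reagents that add atoms: none
Why: Nickel-catalysed reductive cross-electrophile coupling of a primary alkyl iodide with an alkenyl bromide forms the C7–C8 bond without a discrete β-silyloxy organometallic reagent that would eliminate, and leaves the terminal alkene and both stereocenters untouched.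

Step 7
Reactants: 8 4-{(2R,3R)-2-[(tert-butyldimethylsilyl)oxy]-3-methylpent-4-en-1-yl}-3-methylfuran-2(5H)-one
Product: 10 4-{(2R,3R)-2-[(tert-butyldimethylsilyl)oxy]-5-hydroxy-3-methylpentyl}-3-methylfuran-2(5H)-one, via alkylborane 9 (not isolated)
Conditions: 9-BBN, THF, 0 °C → rt; then NaBO3·4H2O, H2O, rt
Reagents that add atoms: sodium perborate ([Na+].[O-]OB=O)
Why: Anti-Markovnikov hydroboration–oxidation, in which the bulky borane adds only to the terminal carbon of the monosubstituted alkene and ignores the tetrasubstituted electron-poor butenolide, while the mild perborate oxidation spares the lactone.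

Step 8
Reactants: 10 4-{(2R,3R)-2-[(tert-butyldimethylsilyl)oxy]-5-hydroxy-3-methylpentyl}-3-methylfuran-2(5H)-one
Product: 11 (3R,4R)-4-[(tert-butyldimethylsilyl)oxy]-3-methyl-5-(4-methyl-5-oxo-2,5-dihydrofuran-3-yl)pentanal
Conditions: Dess–Martin periodinane, NaHCO3, CH2Cl2, 0 °C → rt
Reagents that add atoms: none
Why: Dess–Martin oxidation of the primary alcohol to the aldehyde under buffered conditions that do not enolize the butenolide.

Step 9
Reactants: 11 (3R,4R)-4-[(tert-butyldimethylsilyl)oxy]-3-methyl-5-(4-methyl-5-oxo-2,5-dihydrofuran-3-yl)pentanal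
Product: 12 (3R,4R)-4-[(tert-butyldimethylsilyl)oxy]-3-methyl-2-methylidene-5-(4-methyl-5-oxo-2,5-dihydrofuran-3-yl)pentanal
Conditions: 37% aq. CH2O, pyrrolidine (10 mol%), EtCO2H (10 mol%), i-PrOH, 45 °C
Reagents that add atoms: formaldehyde (C=O)
Why: Organocatalytic α-methylenation (Mannich condensation through the enamine followed by loss of the amine) converts the only α-CH2 of the aldehyde into the C1=C2 methylene without a base strong enough to deprotonate the butenolide.

Step 10
Reactants: 12 (3R,4R)-4-[(tert-butyldimethylsilyl)oxy]-3-methyl-2-methylidene-5-(4-methyl-5-oxo-2,5-dihydrofuran-3-yl)pentanal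
Product: 15 (5R,6R,8R,8aR)-5-[(tert-butyldimethylsilyl)oxy]-8-hydroxy-3,6-dimethyl-7-methylidene-4,5,6,7,8,8a-hexahydro-2H-cyclohepta[b]furan-2-one, via silyloxyfuran 13 (not isolated), via trimethylsilyl ether 14 (not isolated)
Conditions: TMSOTf (1.3 equiv), i-Pr2NEt (1.2 equiv), CH2Cl2 (0.005 M), −78 → −20 °C; then 10% aq. citric acid, MeOH, 0 °C
Reagents that add atoms: none
Why: Soft enolization by TMSOTf/i-Pr2NEt turns the butenolide of 12 into the 2-silyloxyfuran 13, whose C6 (furan C5, the vinylogous α-carbon of the C12 carbonyl) attacks the silyl-activated C5 aldehyde through an open transition state; silyl transfer to the aldolate gives 14 and mild acid frees 15. The closest known reaction types are the vinylogous Mukaiyama aldol addition of 2-silyloxyfurans to aldehydes and one-pot silyl triflate/amine enol silane formation–Mukaiyama aldol sequences. The only ring closed is the cycloheptane (C5–C6 bond), in a 7-(enolendo)-exo-trig mode. C5 and C6 are set together by the resident C9 and C10 centers: in the chair-like transition state the C9 silyloxy and C10 methyl groups stay pseudo-equatorial and the aldehyde and furan oxygens both point outward, which gives the trans (threo) C5–O/C6–O pair that silyloxyfuran additions favor in any case and places all four substituents (C5, C6, C9, C10) equatorial on the twist-chair, the same arrangement that base-mediated equilibration at C6 would reach. The step needs γ- over α-attack of the dienoxysilane (the α-carbon C11 carries a methyl group and would become quaternary), 1,2- over 1,4-addition to the 2-substituted acrolein (silyl-activated aldehydes react at the carbonyl carbon at low temperature) and cyclization over oligomerization (high dilution).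

Step 11
Reactants: 15 (5R,6R,8R,8aR)-5-[(tert-butyldimethylsilyl)oxy]-8-hydroxy-3,6-dimethyl-7-methylidene-4,5,6,7,8,8a-hexahydro-2H-cyclohepta[b]furan-2-one
Product: 16 (5R,6R,8R,8aR)-5-[(tert-butyldimethylsilyl)oxy]-3,6-dimethyl-7-methylidene-2-oxo-4,5,6,7,8,8a-hexahydro-2H-cyclohepta[b]furan-8-yl 2-methylpropanoate
Conditions: (i-PrCO)2O, pyridine, DMAP (cat.), CH2Cl2, 0 °C
Reagents that add atoms: 2-methylpropanoic anhydride (CC(C)C(=O)OC(=O)C(C)C)
Why: Nucleophile-catalysed acylation of the only free hydroxyl, run with a weak base at low temperature so that the γ-proton at C6 is not removed and no vinylogous elimination to the alkylidene butenolide sets in.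

Step 12
Reactants: 16 (5R,6R,8R,8aR)-5-[(tert-butyldimethylsilyl)oxy]-3,6-dimethyl-7-methylidene-2-oxo-4,5,6,7,8,8a-hexahydro-2H-cyclohepta[b]furan-8-yl 2-methylpropanoate
Product: 17 (5R,6S,7R,8S,8aR)-5-[(tert-butyldimethylsilyl)oxy]-7-hydroxy-7-(hydroxymethyl)-3,6-dimethyl-2-oxo-4,5,6,7,8,8a-hexahydro-2H-cyclohepta[b]furan-8-yl 2-methylpropanoate
Conditions: OsO4 (5 mol%), NMO, acetone–H2O, 0 °C → rt
Reagents that add atoms: osmium tetroxide (O=[Os](=O)(=O)=O); N-methylmorpholine N-oxide (C[N+]1([O-])CCOCC1); water (O)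
Why: Catalytic osmylation (Upjohn dihydroxylation) attacks the electron-rich 1,1-disubstituted alkene in preference to the electron-poor butenolide and is expected to approach anti to the allylic C5 acyloxy group, which should place the new tertiary C1 hydroxyl trans to the C5 ester.

Step 13
Reactants: 17 (5R,6S,7R,8S,8aR)-5-[(tert-butyldimethylsilyl)oxy]-7-hydroxy-7-(hydroxymethyl)-3,6-dimethyl-2-oxo-4,5,6,7,8,8a-hexahydro-2H-cyclohepta[b]furan-8-yl 2-methylpropanoate
Product: 18 (3R,3aS,5R,6S,7R,8S,8aR)-5-[(tert-butyldimethylsilyl)oxy]-7-hydroxy-7-(hydroxymethyl)-3,6-dimethyl-2-oxooctahydro-2H-cyclohepta[b]furan-8-yl 2-methylpropanoate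
Conditions: H2 (60 bar), 5% Rh/Al2O3, EtOAc, rt
Reagents that add atoms: none
Why: Heterogeneous hydrogenation of the tetrasubstituted butenolide by syn addition from the face of the small C6–H (anti to the C5 branch) should give the cis-fused lactone with H6, H7 and H11 all cis, so that C7 and C11 are set in one operation.

Step 14
Reactants: 18 (3R,3aS,5R,6S,7R,8S,8aR)-5-[(tert-butyldimethylsilyl)oxy]-7-hydroxy-7-(hydroxymethyl)-3,6-dimethyl-2-oxooctahydro-2H-cyclohepta[b]furan-8-yl 2-methylpropanoate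
Product: 19 (3R,3aS,5R,6S,7S,8S,8aR)-5-[(tert-butyldimethylsilyl)oxy]-7-formyl-7-hydroxy-3,6-dimethyl-2-oxooctahydro-2H-cyclohepta[b]furan-8-yl 2-methylpropanoate
Conditions: (COCl)2, DMSO, CH2Cl2, −78 °C; Et3N, −78 → 0 °C
Reagents that add atoms: none
Why: Swern oxidation converts the primary alcohol into the aldehyde, cannot oxidize the tertiary C1 hydroxyl and does not cleave the 1,2-diol.

Step 15
Reactants: 19 (3R,3aS,5R,6S,7S,8S,8aR)-5-[(tert-butyldimethylsilyl)oxy]-7-formyl-7-hydroxy-3,6-dimethyl-2-oxooctahydro-2H-cyclohepta[b]furan-8-yl 2-methylpropanoate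
Product: 20 (3R,3aS,5R,6S,7R,8S,8aR)-5-[(tert-butyldimethylsilyl)oxy]-7-hydroxy-7-[(2E)-1-hydroxybut-2-en-1-yl]-3,6-dimethyl-2-oxooctahydro-2H-cyclohepta[b]furan-8-yl 2-methylpropanoate (both carbinol epimers)
Conditions: (E)-1-bromoprop-1-ene, CrCl2, NiCl2 (cat.), DMSO, rt
Reagents that add atoms: (E)-1-bromoprop-1-ene (C/C=C/Br)
Why: Nozaki–Hiyama–Kishi alkenylation, in which the alkenylchromium reagent adds only to the aldehyde, keeps the E geometry of the bromide and tolerates the esters and the free tertiary hydroxyl, while the configuration of the new carbinol is irrelevant because it is oxidized next.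

Step 16
Reactants: 20 (3R,3aS,5R,6S,7R,8S,8aR)-5-[(tert-butyldimethylsilyl)oxy]-7-hydroxy-7-[(2E)-1-hydroxybut-2-en-1-yl]-3,6-dimethyl-2-oxooctahydro-2H-cyclohepta[b]furan-8-yl 2-methylpropanoate
Product: 21 (3R,3aS,5R,6S,7S,8S,8aR)-7-[(2E)-but-2-enoyl]-5-[(tert-butyldimethylsilyl)oxy]-7-hydroxy-3,6-dimethyl-2-oxooctahydro-2H-cyclohepta[b]furan-8-yl 2-methylpropanoate
Conditions: IBX, DMSO, rt
Reagents that add atoms: none
Why: IBX oxidation of the allylic secondary alcohol gives the α-hydroxy enone, since this reagent oxidizes 1,2-diols to α-ketols without C–C cleavage and cannot oxidize the tertiary alcohol.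

Step 17
Reactants: 21 (3R,3aS,5R,6S,7S,8S,8aR)-7-[(2E)-but-2-enoyl]-5-[(tert-butyldimethylsilyl)oxy]-7-hydroxy-3,6-dimethyl-2-oxooctahydro-2H-cyclohepta[b]furan-8-yl 2-methylpropanoate
Product: 22 (3R,3aS,5R,6S,7S,8S,8aR)-7-[(2E)-but-2-enoyl]-5,7-dihydroxy-3,6-dimethyl-2-oxooctahydro-2H-cyclohepta[b]furan-8-yl 2-methylpropanoate (target)
Conditions: HF·pyridine, pyridine, THF, 0 °C → rt
Reagents that add atoms: none
Why: Fluoride-mediated cleavage of the secondary silyl ether under buffered acidic conditions that should avoid acyl migration, lactone opening and conjugate addition to the enone.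

**Compound list**

1 | (tert-butyldimethylsilyloxy)acetaldehyde | O=CCO[Si](C)(C)C(C)(C)C | starting material
2 | (2S,3R)-1-[(tert-butyldimethylsilyl)oxy]-3-methylpent-4-en-2-ol | C=C[C@@H](C)[C@H](O)CO[Si](C)(C)C(C)(C)C | intermediate
3 | (2S,3R)-1,2-bis[(tert-butyldimethylsilyl)oxy]-3-methylpent-4-ene | C=C[C@@H](C)[C@H](O[Si](C)(C)C(C)(C)C)CO[Si](C)(C)C(C)(C)C | intermediate
4 | (2S,3R)-2-[(tert-butyldimethylsilyl)oxy]-3-methylpent-4-en-1-ol | C=C[C@@H](C)[C@H](O[Si](C)(C)C(C)(C)C)CO | intermediate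
5 | tert-butyl{[(2S,3R)-1-iodo-3-methylpent-4-en-2-yl]oxy}dimethylsilane | C=C[C@@H](C)[C@H](O[Si](C)(C)C(C)(C)C)CI | intermediate
6 | 4-hydroxy-3-methylfuran-2(5H)-one (α-methyltetronic acid) | CC1=C(O)COC1=O | starting material
7 | 4-bromo-3-methylfuran-2(5H)-one | CC1=C(Br)COC1=O | intermediate
8 | 4-{(2R,3R)-2-[(tert-butyldimethylsilyl)oxy]-3-methylpent-4-en-1-yl}-3-methylfuran-2(5H)-one | C=C[C@@H](C)[C@H](O[Si](C)(C)C(C)(C)C)CC1=C(C)C(=O)OC1 | intermediate
9 | B-{(3R,4R)-4-[(tert-butyldimethylsilyl)oxy]-3-methyl-5-(4-methyl-5-oxo-2,5-dihydrofuran-3-yl)pentyl}-9-borabicyclo[3.3.1]nonane | C1CC2CCCC(C1)B2CC[C@@H](C)[C@H](O[Si](C)(C)C(C)(C)C)CC1=C(C)C(=O)OC1 | intermediate (not isolated)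
10 | 4-{(2R,3R)-2-[(tert-butyldimethylsilyl)oxy]-5-hydroxy-3-methylpentyl}-3-methylfuran-2(5H)-one | OCC[C@@H](C)[C@H](O[Si](C)(C)C(C)(C)C)CC1=C(C)C(=O)OC1 | intermediate
11 | (3R,4R)-4-[(tert-butyldimethylsilyl)oxy]-3-methyl-5-(4-methyl-5-oxo-2,5-dihydrofuran-3-yl)pentanal | O=CC[C@@H](C)[C@H](O[Si](C)(C)C(C)(C)C)CC1=C(C)C(=O)OC1 | intermediate
12 | (3R,4R)-4-[(tert-butyldimethylsilyl)oxy]-3-methyl-2-methylidene-5-(4-methyl-5-oxo-2,5-dihydrofuran-3-yl)pentanal | O=CC(=C)[C@@H](C)[C@H](O[Si](C)(C)C(C)(C)C)CC1=C(C)C(=O)OC1 | intermediate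
13 | (3R,4R)-4-[(tert-butyldimethylsilyl)oxy]-3-methyl-2-methylidene-5-{4-methyl-5-[(trimethylsilyl)oxy]furan-3-yl}pentanal | O=CC(=C)[C@@H](C)[C@H](O[Si](C)(C)C(C)(C)C)Cc1coc(O[Si](C)(C)C)c1C | intermediate (not isolated)
14 | (5R,6R,8R,8aR)-5-[(tert-butyldimethylsilyl)oxy]-3,6-dimethyl-7-methylidene-8-[(trimethylsilyl)oxy]-4,5,6,7,8,8a-hexahydro-2H-cyclohepta[b]furan-2-one | C=C1[C@@H](C)[C@H](O[Si](C)(C)C(C)(C)C)CC2=C(C)C(=O)O[C@H]2[C@@H]1O[Si](C)(C)C | intermediate (not isolated)
15 | (5R,6R,8R,8aR)-5-[(tert-butyldimethylsilyl)oxy]-8-hydroxy-3,6-dimethyl-7-methylidene-4,5,6,7,8,8a-hexahydro-2H-cyclohepta[b]furan-2-one | C=C1[C@@H](C)[C@H](O[Si](C)(C)C(C)(C)C)CC2=C(C)C(=O)O[C@H]2[C@@H]1O | intermediate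
16 | (5R,6R,8R,8aR)-5-[(tert-butyldimethylsilyl)oxy]-3,6-dimethyl-7-methylidene-2-oxo-4,5,6,7,8,8a-hexahydro-2H-cyclohepta[b]furan-8-yl 2-methylpropanoate | C=C1[C@@H](C)[C@H](O[Si](C)(C)C(C)(C)C)CC2=C(C)C(=O)O[C@H]2[C@@H]1OC(=O)C(C)C | intermediate
17 | (5R,6S,7R,8S,8aR)-5-[(tert-butyldimethylsilyl)oxy]-7-hydroxy-7-(hydroxymethyl)-3,6-dimethyl-2-oxo-4,5,6,7,8,8a-hexahydro-2H-cyclohepta[b]furan-8-yl 2-methylpropanoate | OC[C@]1(O)[C@@H](C)[C@H](O[Si](C)(C)C(C)(C)C)CC2=C(C)C(=O)O[C@H]2[C@@H]1OC(=O)C(C)C | intermediate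
18 | (3R,3aS,5R,6S,7R,8S,8aR)-5-[(tert-butyldimethylsilyl)oxy]-7-hydroxy-7-(hydroxymethyl)-3,6-dimethyl-2-oxooctahydro-2H-cyclohepta[b]furan-8-yl 2-methylpropanoate | OC[C@]1(O)[C@@H](C)[C@H](O[Si](C)(C)C(C)(C)C)C[C@@H]2[C@@H](OC(=O)[C@@H]2C)[C@@H]1OC(=O)C(C)C | intermediate
19 | (3R,3aS,5R,6S,7S,8S,8aR)-5-[(tert-butyldimethylsilyl)oxy]-7-formyl-7-hydroxy-3,6-dimethyl-2-oxooctahydro-2H-cyclohepta[b]furan-8-yl 2-methylpropanoate | O=C[C@]1(O)[C@@H](C)[C@H](O[Si](C)(C)C(C)(C)C)C[C@@H]2[C@@H](OC(=O)[C@@H]2C)[C@@H]1OC(=O)C(C)C | intermediate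
20 | (3R,3aS,5R,6S,7R,8S,8aR)-5-[(tert-butyldimethylsilyl)oxy]-7-hydroxy-7-[(2E)-1-hydroxybut-2-en-1-yl]-3,6-dimethyl-2-oxooctahydro-2H-cyclohepta[b]furan-8-yl 2-methylpropanoate (both carbinol epimers) | C/C=C/C(O)[C@]1(O)[C@@H](C)[C@H](O[Si](C)(C)C(C)(C)C)C[C@@H]2[C@@H](OC(=O)[C@@H]2C)[C@@H]1OC(=O)C(C)C | intermediate
21 | (3R,3aS,5R,6S,7S,8S,8aR)-7-[(2E)-but-2-enoyl]-5-[(tert-butyldimethylsilyl)oxy]-7-hydroxy-3,6-dimethyl-2-oxooctahydro-2H-cyclohepta[b]furan-8-yl 2-methylpropanoate | C/C=C/C(=O)[C@]1(O)[C@@H](C)[C@H](O[Si](C)(C)C(C)(C)C)C[C@@H]2[C@@H](OC(=O)[C@@H]2C)[C@@H]1OC(=O)C(C)C | intermediate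
22 | (3R,3aS,5R,6S,7S,8S,8aR)-7-[(2E)-but-2-enoyl]-5,7-dihydroxy-3,6-dimethyl-2-oxooctahydro-2H-cyclohepta[b]furan-8-yl 2-methylpropanoate | C/C=C/C(=O)[C@]1(O)[C@@H](C)[C@H](O)C[C@@H]2[C@@H](OC(=O)[C@@H]2C)[C@@H]1OC(=O)C(C)C | target

**Step count and risks**

Total step count: 17. Longest linear sequence: 16 steps (steps 1–4 and 6–17; step 5 prepares the coupling partner).

Steps most likely to fail:

1. Step 10 (key step). The ring closure may show insufficient facial discrimination, so that C5/C6 diastereomers form, possibly together with some conjugate addition to the enal. The fallback sets out from 12 and comes back at 15. 12 is cyclized under the conditions of step 10 and the unseparated mixture of C5/C6-epimeric alcohols F1 is oxidized (Dess–Martin periodinane, NaHCO3) to the cross-conjugated keto butenolide F2. In F2 the C6 hydrogen is α to the ketone and γ to the lactone carbonyl, so brief treatment with Et3N should equilibrate C6 to the isomer with the lactone oxygen equatorial. Luche reduction (NaBH4, CeCl3·7H2O, MeOH, −78 °C) should then deliver hydride axially and give the equatorial C5 alcohol 15. Stereocontrol is thereby moved from the kinetic C–C bond formation to a thermodynamic epimerization plus a substrate-controlled 1,2-reduction.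

2. Step 6. The alkylnickel intermediate may lose the β-silyloxy group by elimination, and reductive dimerization of 7 or proto-dehalogenation of 5 may compete. The fallback sets out from 5 and comes back at 8, building the butenolide ring on the chain instead of coupling to it. Iodide 5 alkylates the sodium salt of ethyl 1,3-dithiane-2-carboxylate (NaH, DMF) to give dithiane ester F3. LiAlH4 reduces the ester to the primary alcohol F4, and esterification with 2-(diethoxyphosphoryl)propanoic acid (DCC, DMAP) gives the phosphonate ester F5. PhI(OCOCF3)2 in aqueous MeCN unmasks the α-acyloxy ketone F6, and an intramolecular Horner–Wadsworth–Emmons olefination (LiCl, i-Pr2NEt, MeCN) closes the butenolide 8.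

3. Step 12. Facial selectivity of the osmylation may be poor, because the equatorial C10 methyl and the equatorial C5 ester lie on opposite faces of the exocyclic alkene; the isobutyryl group may also migrate to the new primary hydroxyl. The fallback sets out from 15 and comes back at 17. Epoxidation directed by the free C5 hydroxyl (VO(acac)2, t-BuOOH, CH2Cl2) should give the spiro-epoxy alcohol F7 with the oxirane oxygen syn to the C5 hydroxyl. Acylation as in step 11 gives the spiro-epoxy ester F8. Acid-catalysed hydrolysis (HClO4 cat., THF–H2O, 0 °C) should open the oxirane at the tertiary carbon C1 with inversion, so that the C1 hydroxyl ends up trans to the C5 ester and the former oxirane oxygen becomes the primary hydroxyl of 17.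

**Further compounds**

F1 | step 10 | mixture of the C8/C8a epimers of 5-[(tert-butyldimethylsilyl)oxy]-8-hydroxy-3,6-dimethyl-7-methylidene-4,5,6,7,8,8a-hexahydro-2H-cyclohepta[b]furan-2-one (5R,6R fixed) | C=C1[C@@H](C)[C@H](O[Si](C)(C)C(C)(C)C)CC2=C(C)C(=O)OC2C1O
F2 | step 10 | (5R,6R,8aR)-5-[(tert-butyldimethylsilyl)oxy]-3,6-dimethyl-7-methylidene-4,5,6,7-tetrahydro-2H-cyclohepta[b]furan-2,8(8aH)-dione | C=C1[C@@H](C)[C@H](O[Si](C)(C)C(C)(C)C)CC2=C(C)C(=O)O[C@H]2C1=O
F3 | step 6 | ethyl 2-{(2R,3R)-2-[(tert-butyldimethylsilyl)oxy]-3-methylpent-4-en-1-yl}-1,3-dithiane-2-carboxylate | C=C[C@@H](C)[C@H](O[Si](C)(C)C(C)(C)C)CC1(C(=O)OCC)SCCCS1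
F4 | step 6 | (2-{(2R,3R)-2-[(tert-butyldimethylsilyl)oxy]-3-methylpent-4-en-1-yl}-1,3-dithian-2-yl)methanol | C=C[C@@H](C)[C@H](O[Si](C)(C)C(C)(C)C)CC1(CO)SCCCS1
F5 | step 6 | (2-{(2R,3R)-2-[(tert-butyldimethylsilyl)oxy]-3-methylpent-4-en-1-yl}-1,3-dithian-2-yl)methyl 2-(diethoxyphosphoryl)propanoate | C=C[C@@H](C)[C@H](O[Si](C)(C)C(C)(C)C)CC1(COC(=O)C(C)P(=O)(OCC)OCC)SCCCS1
F6 | step 6 | (4R,5R)-4-[(tert-butyldimethylsilyl)oxy]-5-methyl-2-oxohept-6-en-1-yl 2-(diethoxyphosphoryl)propanoate | C=C[C@@H](C)[C@H](O[Si](C)(C)C(C)(C)C)CC(=O)COC(=O)C(C)P(=O)(OCC)OCC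
F7 | step 12 | spiro-epoxy alcohol: C1–C2 oxirane of 15 with the oxirane oxygen syn to the C5 hydroxyl | O1C[C@]12[C@@H](C)[C@H](O[Si](C)(C)C(C)(C)C)CC3=C(C)C(=O)O[C@H]3[C@@H]2O
F8 | step 12 | spiro-epoxy ester: 2-methylpropanoate of F7 | O1C[C@]12[C@@H](C)[C@H](O[Si](C)(C)C(C)(C)C)CC3=C(C)C(=O)O[C@H]3[C@@H]2OC(=O)C(C)C
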